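## Structural features

The target is a flavan-3-ol. A phloroglucinol-type ring A is fused through C4a–C8a to the dihydropyran ring C, which carries the catechol ring B on C2 and a free hydroxyl on C3. C2 and C3 are adjacent stereocentres, (2R,3S), with the aryl group and the hydroxyl trans. The phenolic oxygens O5 and O7 carry 3,4,5-trihydroxybenzoyl (galloyl) esters, while O3, O3' and O4' are free. Fragile points are the two aryl esters (base and nucleophiles), the catechol and pyrogallol units (oxidation), and the C2–O1 bond, a benzylic ether para to a ring B oxygen that ionises in strong acid. The real difficulty is twofold: setting the trans C2/C3 pair in one absolute sense on a ring with no other stereochemical anchor, and telling O5/O7 apart from O3 and the ring B phenols. The key step reads O1–C8a–C4a–C4 as a latent ortho-quinone methide on ring A and C2–C3 as the remnant of an (E)-alkene whose C3 substituent is boron. Boron stands in for the hydroxyl and leaves the regiochemistry of the cycloaddition to the aryl group. One descriptor needs correcting: the 3-boryl flavan with the spatial arrangement of (+)-catechin is (2S,3S), not (2R,3S), because boron ranks below carbon; oxidation to the 3-ol changes the C2 label to R without touching the centre.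

## Logic of the disconnections

15 to 14. Nine benzylic O–CH2 bonds are cut in the retrosynthetic sense: eight benzyl ethers and one benzyl carbonate on O3. All free hydroxyls are thereby masked by groups that fall in one neutral reductive operation, so the oxidation-prone polyphenol appears only at the end. The forward step must spare the aryl esters and the C2–O1 bond, hence a neutral aprotic medium.

14 to 12 and 13. The two aryl ester C(=O)–O bonds at O5 and O7 are cut. This is the convergent point: it removes the two large acyl units and leaves a flavan whose only free hydroxyls are the ones to be acylated. The demand is that O3 and the ring B oxygens are blocked and that the coupling is mild and non-epimerising.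

12 to 11 to 10. Two O–Si bonds are restored on ring A and the O3 carbonate is removed. Ring A oxygens need a group orthogonal to benzyl; silyl ethers serve. O3 needs a group that goes on without an alkoxide (which would strip aryl silyl ethers) and leaves in the final hydrogenolysis. The forward demands are acylation of a hindered secondary hydroxyl under amine base and a buffered fluoride step.

10 to 9. The C3–O bond is traced to a C3–B bond. An oxygen on the alkene would reverse its polarity in the cycloaddition; boron does not, and it is replaced by hydroxyl stereospecifically. The demand is oxidation with retention under mild base.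

9 to 3 and 7, through 8. C3–C4 and O1–C2 are cut, the two bonds of a [4+2] retron in ring C. The molecule falls into a ring A unit carrying C4 and a ring B unit carrying C2 and C3, and both stereocentres arise in one step. The forward step needs pure (E)-geometry, face selection by a chiral catalyst, and ring closure faster than loss of boron or self-alkylation.

3 to 2 to 1. A benzylic C–H bond (retro-reduction) and two O–Si bonds are cut. Commercial 1 already holds ring A with C4 as a formyl group, and its hydrogen-bonded ortho hydroxyl is differentiated for free. The demands are a two-fold silylation that stops, and a reduction that keeps the benzylic oxygen.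

7 to 4 and 5, through 6. The C2=C3 double bond is cut by olefination. Commercial 4 brings ring B with its benzyl ethers and 5 brings C3 with boron attached. The demand is high (E)-selectivity, since alkene geometry becomes the 2,3-relationship.

## Other disconnections considered

Alternative 1: The cut is C2–C3 together with the C3–O bond. In the forward step the ylide of a chiral benzylsulfonium salt carrying the ring B unit (sulfide left open) adds to [2,4,6-tris(tert-butyldimethylsilyloxy)phenyl]acetaldehyde A1 and closes to the (2S,3S)-trans-epoxide A2.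
- In favour: asymmetric epoxidation with aryl-stabilised sulfonium ylides is an established reaction class, so the stereochemistry rests on precedent. On this point the alternative is better than the chosen plan. It is equal in setting both stereocentres and a C–C bond in one step.
- Against: A1 is a strongly enolisable, very electron-rich arylacetaldehyde, and the ylide is generated with base. The 3,4-dialkoxybenzyl sulfonium salt should ionise easily.
- After A2, ring C is still open. One ortho silyl ether must come off and the phenol must open the epoxide at the benzylic carbon (6-endo, inversion) against 5-exo attack at C3 and against SN1 leakage to the cis series.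
- The three silyl ethers cannot be told apart, so closure would give the 3,5,7-triol, which needs chemoselective phenol acylation or re-protection.
- Comparison: the chosen step closes ring C and sets both centres at once, whereas A2 has neither ring C nor a secured C2. Step count should be about equal, possibly one shorter for the alternative if the triol can be acylated selectively.

Alternative 2: The cut is O1–C8a. In the forward step the benzylic hydroxyl of (1R,2S)-2-(benzyloxy)-1-[3,4-bis(benzyloxy)phenyl]-3-[2-bromo-4,6-bis(methoxymethoxy)phenyl]propan-1-ol A3 is joined to the ortho aryl bromide (CuI with a diamine, or Pd(OAc)2 with a bulky biaryl phosphine) to give 3,3',4'-tri-O-benzyl-5,7-bis-O-(methoxymethyl)-(+)-catechin A4.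
- In favour: the C–O bond at C2 is not touched, so the ring closure cannot scramble stereocentres made earlier by dependable methods. This is better than the chosen plan on stereochemical security.
- A4 already has O3 benzylated and O5/O7 masked orthogonally, so only acetal removal, acylation and hydrogenolysis follow. That is shorter than the five operations after 9, and again better.
- Against: A3 needs an anti-diol with differentiated oxygens (syn-dihydroxylation gives the wrong relative configuration, so an inversion or a ketone reduction must be inserted). Ring A must be brominated and loses its symmetry. Secondary benzylic alkoxides on palladium are prone to β-hydride loss, and the copper variant is hot and basic. Acid removal of the acetals meets the acid-labile C2–O1 bond.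
- Comparison: the key step forms one heteroatom bond and no stereocentre, so it is less convergent. Its mechanism is of a known type. The sequence before the key step should be roughly twice as long, so the overall route is longer.

Alternative 3: The cut is C4–C4a. In the forward step ring A of (2S)-2-{(R)-[3,5-bis(allyloxy)phenoxy][3,4-bis(benzyloxy)phenyl]methyl}oxirane A5 attacks the terminal epoxide carbon (6-endo Friedel–Crafts alkylation, Lewis acid or fluorinated alcohol) to give 5,7-di-O-allyl-3',4'-di-O-benzyl-(+)-catechin A6.
- In favour: ring A is symmetric, so both ortho carbons give the same product. The C3 hydroxyl appears directly, with no boron oxidation. Allyl ethers tolerate alkoxide chemistry, which silyl ethers do not. On these three points the alternative is better.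
- Against: A5 contains a benzylic aryl ether at C2, para to a benzyloxy group. The acid that activates the epoxide can ionise it, so an existing stereocentre is exposed in the key step. 5-exo opening at C3 competes.
- A5 itself requires O-alkylation of a phloroglucinol-type phenol by a secondary, electron-rich benzylic carbinol with stereochemical fidelity; partial racemisation and C-alkylation are to be expected.
- Comparison: one ring bond and no stereocentre are formed, against two bonds and two centres in the chosen step. After A6, four operations remain (O3 protection, deallylation, acylation, hydrogenolysis), about equal to the chosen end game. The way to A5 is longer.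

Key step: step 4

Assumption: the sense of induction of the confined acid cannot be predicted; the antipode that gives (2S,3S)-9 is to be selected in a first screen.

Design remarks:
- The salicyl alcohol 3 is kept with a free phenol and silyl ethers. The silyl groups shield C6/C8 against self-alkylation. 3 is fed slowly into excess 7.
- O3 is protected as a benzyl carbonate under amine base, because an alkoxide benzylation would cleave aryl silyl ethers.
- The gallate is introduced from the free acid by carbodiimide coupling, which saves an acid chloride step.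

## Route

Step 1
Reactants: 1 2,4,6-trihydroxybenzaldehyde
Product: 2 2-hydroxy-4,6-bis(tert-butyldimethylsilyloxy)benzaldehyde
Conditions: TBSCl (2.1 equiv), imidazole, CH2Cl2/DMF, 0 °C
Reagents that add atoms: tert-butyldimethylsilyl chloride, CC(C)(C)[Si](C)(C)Cl
Why: Phenol silylation; the hydroxyl para to the formyl group and one ortho hydroxyl react, while the last ortho hydroxyl is held in a hydrogen bond to the carbonyl, so two equivalents should stop at 2.

Step 2
Reactants: 2 2-hydroxy-4,6-bis(tert-butyldimethylsilyloxy)benzaldehyde
Product: 3 2-(hydroxymethyl)-3,5-bis(tert-butyldimethylsilyloxy)phenol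
Conditions: NaBH4, THF/MeOH, −20 °C; pH 7 phosphate buffer; no acid, no silica without Et3N
Reagents that add atoms: none
Why: Borohydride reduction of an aryl aldehyde; low temperature and a buffered quench keep the electron-rich benzylic alkoxide from expelling its oxygen and from picking up the neighbouring silyl group.

Step 3
Reactants: 4 3,4-bis(benzyloxy)benzaldehyde, 5 bis(pinacolatoboryl)methane
Product: 7 (E)-2-[3,4-bis(benzyloxy)styryl]-4,4,5,5-tetramethyl-1,3,2-dioxaborolane, via lithiated bis(pinacolatoboryl)methane 6 (not isolated)
Conditions: lithium 2,2,6,6-tetramethylpiperidide (from 2,2,6,6-tetramethylpiperidine, n-BuLi), THF, 0 °C; then 4, −78 °C → rt; H2O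
Reagents that add atoms: none
Why: Boron–Wittig olefination; the α-boryl carbanion 6 adds to the aldehyde and syn elimination of the boron–oxygen pair is known to give (E)-alkenyl pinacol boronates from aryl aldehydes.

Step 4
Reactants: 3 2-(hydroxymethyl)-3,5-bis(tert-butyldimethylsilyloxy)phenol, 7 (E)-2-[3,4-bis(benzyloxy)styryl]-4,4,5,5-tetramethyl-1,3,2-dioxaborolane
Product: 9 (2S,3S)-2-[3,4-bis(benzyloxy)phenyl]-5,7-bis(tert-butyldimethylsilyloxy)-3-(4,4,5,5-tetramethyl-1,3,2-dioxaborolan-2-yl)chromane (2,3-trans), via ortho-quinone methide 8 (not isolated)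
Conditions: confined imidodiphosphorimidate Brønsted acid (two 3,3'-diaryl-BINOL units, N-triflyl groups; 5 mol %), 7 (1.5 equiv), 5 Å MS, toluene/CHCl3, −30 °C, slow addition of 3; Et3N quench
Reagents that add atoms: none
Why: Proposed new method: the confined acid dehydrates 3 to the quinone methide 8, held as a contact ion pair of the hydroxybenzylic cation and the chiral anion; the boron-bearing carbon of 7, the nucleophilic end of a para-alkoxystyrene, bonds to C4 while charge builds at the benzylic carbon, and O1 collapses onto that carbon in one asynchronous inverse-demand hetero-Diels–Alder event. The closest known reaction type is the chiral Brønsted-acid-catalysed [4+2] cycloaddition of in situ ortho-quinone methides with styrenes to 2-arylchromans; an alkenylboronate partner and an unsubstituted methide carbon are not covered by it. Ring C is closed by cycloaddition, the intermolecular C3–C4 bond leading and the six-membered ring being completed by O1–C2 bond formation inside the ion pair. The relative configuration of C2 and C3 comes from the (E)-geometry of 7, carried suprafacially into the 2,3-trans arrangement, which is also the more stable diequatorial one should closure be stepwise. The absolute configuration of both centres must come from the chiral anion, which has to select one alkene face because the methide carbon has no substituent. Regiochemistry is secured by the substrate, since aryl conjugation puts the positive charge on C2 and makes the boron-bearing carbon the nucleophile. The step also needs ring closure to beat loss of boron from the β-boryl cation and Friedel–Crafts capture of 8 by another ring A; the hindered, weakly Lewis-acidic pinacol ester, the silyl shielding of C6/C8, slow addition and low temperature serve this.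

Step 5
Reactants: 9 (2S,3S)-2-[3,4-bis(benzyloxy)phenyl]-5,7-bis(tert-butyldimethylsilyloxy)-3-(4,4,5,5-tetramethyl-1,3,2-dioxaborolan-2-yl)chromane
Product: 10 (2R,3S)-2-[3,4-bis(benzyloxy)phenyl]-5,7-bis(tert-butyldimethylsilyloxy)chroman-3-ol
Conditions: NaBO3·4H2O, THF/H2O, 0 °C → rt
Reagents that add atoms: sodium perborate (tetrahydrate), [Na+].[Na+].O[B-]1(O)OO[B-](O)(O)OO1
Why: Perborate oxidation of a secondary alkyl pinacol boronate; C3 migrates from boron to oxygen with retention, so the trans relationship and absolute configuration are kept. Perborate oxidation of 3-borylchromans is a known reaction type, and it is the mildest basic oxidant for sparing the aryl silyl ethers.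

Step 6
Reactants: 10 (2R,3S)-2-[3,4-bis(benzyloxy)phenyl]-5,7-bis(tert-butyldimethylsilyloxy)chroman-3-ol
Product: 11 benzyl (2R,3S)-2-[3,4-bis(benzyloxy)phenyl]-5,7-bis(tert-butyldimethylsilyloxy)chroman-3-yl carbonate
Conditions: CbzCl, pyridine, DMAP (cat.), CH2Cl2, 0 °C → rt
Reagents that add atoms: benzyl chloroformate, O=C(Cl)OCc1ccccc1
Why: Carbonate formation at the secondary hydroxyl under amine base; no alkoxide is formed, so the aryl silyl ethers stay, and the benzyl carbonate leaves in the final hydrogenolysis.

Step 7
Reactants: 11 benzyl (2R,3S)-2-[3,4-bis(benzyloxy)phenyl]-5,7-bis(tert-butyldimethylsilyloxy)chroman-3-yl carbonate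
Product: 12 benzyl (2R,3S)-2-[3,4-bis(benzyloxy)phenyl]-5,7-dihydroxychroman-3-yl carbonate
Conditions: TBAF, AcOH, THF, 0 °C
Reagents that add atoms: none
Why: Fluoride cleavage of aryl silyl ethers; acetic acid buffers the phenoxides so that the carbonate, the benzyl ethers and C2 are untouched.

Step 8
Reactants: 12 benzyl (2R,3S)-2-[3,4-bis(benzyloxy)phenyl]-5,7-dihydroxychroman-3-yl carbonate, 13 3,4,5-tris(benzyloxy)benzoic acid
Product: 14 (2R,3S)-3-[(benzyloxycarbonyl)oxy]-2-[3,4-bis(benzyloxy)phenyl]chromane-5,7-diyl bis[3,4,5-tris(benzyloxy)benzoate]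
Conditions: 13 (2.4 equiv), EDC·HCl, DMAP (cat.), CH2Cl2, 0 °C → rt
Reagents that add atoms: none
Why: Steglich esterification of both phenols; O3 is blocked, so only the two aryl gallate esters of the target can form.

Step 9
Reactants: 14 (2R,3S)-3-[(benzyloxycarbonyl)oxy]-2-[3,4-bis(benzyloxy)phenyl]chromane-5,7-diyl bis[3,4,5-tris(benzyloxy)benzoate]
Product: 15 (+)-catechin 5,7-di-O-gallate, (2R,3S)-2-(3,4-dihydroxyphenyl)-3-hydroxychromane-5,7-diyl bis(3,4,5-trihydroxybenzoate)
Conditions: H2 (1 atm), Pd(OH)2/C, THF/EtOAc, rt; filtration under argon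
Reagents that add atoms: none
Why: Hydrogenolysis of eight benzyl ethers and the benzyl carbonate, which loses CO2; aryl esters are inert, and a neutral aprotic medium avoids transesterification and epimerisation at C2.

## Compound list

1 | 2,4,6-trihydroxybenzaldehyde | O=Cc1c(O)cc(O)cc1O | starting material
2 | 2-hydroxy-4,6-bis(tert-butyldimethylsilyloxy)benzaldehyde | O=Cc1c(O)cc(O[Si](C)(C)C(C)(C)C)cc1O[Si](C)(C)C(C)(C)C | intermediate
3 | 2-(hydroxymethyl)-3,5-bis(tert-butyldimethylsilyloxy)phenol | OCc1c(O)cc(O[Si](C)(C)C(C)(C)C)cc1O[Si](C)(C)C(C)(C)C | intermediate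
4 | 3,4-bis(benzyloxy)benzaldehyde | O=Cc1ccc(OCc2ccccc2)c(OCc2ccccc2)c1 | starting material
5 | bis(pinacolatoboryl)methane | CC1(C)OB(CB2OC(C)(C)C(C)(C)O2)OC1(C)C | starting material
6 | [bis(4,4,5,5-tetramethyl-1,3,2-dioxaborolan-2-yl)methyl]lithium | [Li]C(B1OC(C)(C)C(C)(C)O1)B1OC(C)(C)C(C)(C)O1 | intermediate
7 | (E)-2-[3,4-bis(benzyloxy)styryl]-4,4,5,5-tetramethyl-1,3,2-dioxaborolane | CC1(C)OB(/C=C/c2ccc(OCc3ccccc3)c(OCc3ccccc3)c2)OC1(C)C | intermediate
8 | 3,5-bis(tert-butyldimethylsilyloxy)-6-methylidenecyclohexa-2,4-dien-1-one (ortho-quinone methide, ion-paired with the acid) | C=C1C(=O)C=C(O[Si](C)(C)C(C)(C)C)C=C1O[Si](C)(C)C(C)(C)C | intermediate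
9 | (2S,3S)-2-[3,4-bis(benzyloxy)phenyl]-5,7-bis(tert-butyldimethylsilyloxy)-3-(4,4,5,5-tetramethyl-1,3,2-dioxaborolan-2-yl)chromane (2,3-trans) | CC(C)(C)[Si](C)(C)Oc1cc(O[Si](C)(C)C(C)(C)C)c2c(c1)O[C@H](c1ccc(OCc3ccccc3)c(OCc3ccccc3)c1)[C@@H](B1OC(C)(C)C(C)(C)O1)C2 | intermediate
10 | (2R,3S)-2-[3,4-bis(benzyloxy)phenyl]-5,7-bis(tert-butyldimethylsilyloxy)chroman-3-ol | CC(C)(C)[Si](C)(C)Oc1cc(O[Si](C)(C)C(C)(C)C)c2c(c1)O[C@H](c1ccc(OCc3ccccc3)c(OCc3ccccc3)c1)[C@@H](O)C2 | intermediate
11 | benzyl (2R,3S)-2-[3,4-bis(benzyloxy)phenyl]-5,7-bis(tert-butyldimethylsilyloxy)chroman-3-yl carbonate | CC(C)(C)[Si](C)(C)Oc1cc(O[Si](C)(C)C(C)(C)C)c2c(c1)O[C@H](c1ccc(OCc3ccccc3)c(OCc3ccccc3)c1)[C@@H](OC(=O)OCc1ccccc1)C2 | intermediate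
12 | benzyl (2R,3S)-2-[3,4-bis(benzyloxy)phenyl]-5,7-dihydroxychroman-3-yl carbonate | Oc1cc(O)c2c(c1)O[C@H](c1ccc(OCc3ccccc3)c(OCc3ccccc3)c1)[C@@H](OC(=O)OCc1ccccc1)C2 | intermediate
13 | 3,4,5-tris(benzyloxy)benzoic acid | OC(=O)c1cc(OCc2ccccc2)c(OCc2ccccc2)c(OCc2ccccc2)c1 | starting material
14 | (2R,3S)-3-[(benzyloxycarbonyl)oxy]-2-[3,4-bis(benzyloxy)phenyl]chromane-5,7-diyl bis[3,4,5-tris(benzyloxy)benzoate] | O=C(Oc1cc(OC(=O)c2cc(OCc3ccccc3)c(OCc3ccccc3)c(OCc3ccccc3)c2)c2c(c1)O[C@H](c1ccc(OCc3ccccc3)c(OCc3ccccc3)c1)[C@@H](OC(=O)OCc1ccccc1)C2)c1cc(OCc2ccccc2)c(OCc2ccccc2)c(OCc2ccccc2)c1 | intermediate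
15 | (+)-catechin 5,7-di-O-gallate, (2R,3S)-2-(3,4-dihydroxyphenyl)-3-hydroxychromane-5,7-diyl bis(3,4,5-trihydroxybenzoate) | O=C(Oc1cc(OC(=O)c2cc(O)c(O)c(O)c2)c2c(c1)O[C@H](c1ccc(O)c(O)c1)[C@@H](O)C2)c1cc(O)c(O)c(O)c1 | target

## Step count and least certain steps

Total step count: 9. Longest linear sequence: 8 steps (steps 1, 2, 4, 5, 6, 7, 8, 9, from 1).

Step 4 (key step). The most likely failure is poor facial selectivity: the chiral anion must tell the alkene faces apart although the methide carbon has no substituent and both partners are bulky for a confined pocket. Next are loss of boron from the β-boryl benzylic cation before O1 closes (alkenyl transfer in place of cycloaddition) and oligomerisation by Friedel–Crafts attack of the methide on ring A. The fallback uses known chemistry, sets out from 2 and 7 and rejoins at 10, bypassing 9 and step 5.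
- The pinacol ester of 7 is cleaved (NaIO4, NH4OAc, acetone/H2O) to (E)-[3,4-bis(benzyloxy)styryl]boronic acid F1.
- F1 is condensed with 2 under secondary-amine catalysis (dibenzylamine, toluene, 80 °C; Petasis-type alkenyl transfer, loss of the amine, oxa-6π closure) to racemic 2-[3,4-bis(benzyloxy)phenyl]-5,7-bis(tert-butyldimethylsilyloxy)-2H-chromene F2.
- Hydroboration–oxidation (BH3·THF, then NaBO3·4H2O) places boron on C3 anti to the C2 aryl group and should give racemic 2,3-trans-2-[3,4-bis(benzyloxy)phenyl]-5,7-bis(tert-butyldimethylsilyloxy)chroman-3-ol F3.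
- The enantiomers of F3 are separated by preparative chromatography on a chiral stationary phase; the (2R,3S) enantiomer is 10.

Step 2. The benzylic oxygen may be expelled from the ortho-phenoxide (quinone methide formation and hydride capture, that is over-reduction). A silyl group may shift from the neighbouring phenol oxygen to the benzylic alkoxide. The product may self-condense on acidic contact. The fallback sets out from 2 and rejoins at 3.
- The phenol is capped by Mitsunobu allylation (allyl alcohol, PPh3, DIAD) to give 2-(allyloxy)-4,6-bis(tert-butyldimethylsilyloxy)benzaldehyde F4.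
- NaBH4 reduction, now without an ortho-phenoxide, gives [2-(allyloxy)-4,6-bis(tert-butyldimethylsilyloxy)phenyl]methanol F5.
- The allyl group is removed under neutral conditions (Pd(PPh3)4, morpholine, THF, rt) to give 3.

Step 5. The basic peroxide medium may erode the aryl silyl ethers. Less likely, the boron ate complex may open ring C by β-elimination of the antiperiplanar aryloxide in competition with the 1,2-shift. The fallback sets out from 9 and rejoins at 15, replacing steps 5 to 9; it gives up O3 protection and turns desilylation into the plan.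
- 9 is oxidised as in step 5 and silyl removal is completed with TBAF/AcOH to give (2R,3S)-2-[3,4-bis(benzyloxy)phenyl]chromane-3,5,7-triol F6.
- 13 is converted with oxalyl chloride and catalytic DMF into 3,4,5-tris(benzyloxy)benzoyl chloride F7.
- F6 is acylated on its two phenoxides only (F7, Et3N, CH2Cl2, −20 °C, no acyl-transfer catalyst) to (2R,3S)-2-[3,4-bis(benzyloxy)phenyl]-3-hydroxychromane-5,7-diyl bis[3,4,5-tris(benzyloxy)benzoate] F8.
- Hydrogenolysis (H2, Pd(OH)2/C) gives 15.
- Should ring opening be the problem, the fallback of step 4 applies, since it reaches 10 through a dialkylborane oxidation known on this ring system.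

Step 3. The (E)-geometry may be eroded or the olefination of an electron-rich aldehyde may stall; any (Z)-isomer would be carried into the 2,3-cis series. The fallback sets out from 4 and rejoins at 7.
- Ohira–Bestmann homologation (dimethyl (1-diazo-2-oxopropyl)phosphonate, K2CO3, MeOH) gives 1,2-bis(benzyloxy)-4-ethynylbenzene F9.
- Syn-hydroboration with pinacolborane (Cp2Zr(H)Cl cat.) fixes the (E)-geometry and gives 7.

## Further compounds

F1 | step 4 | (E)-[3,4-bis(benzyloxy)styryl]boronic acid | OB(O)/C=C/c1ccc(OCc2ccccc2)c(OCc2ccccc2)c1
F2 | step 4 | racemic 2-[3,4-bis(benzyloxy)phenyl]-5,7-bis(tert-butyldimethylsilyloxy)-2H-chromene | CC(C)(C)[Si](C)(C)Oc1cc(O[Si](C)(C)C(C)(C)C)c2C=CC(c3ccc(OCc4ccccc4)c(OCc4ccccc4)c3)Oc2c1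
F3 | step 4 | racemic 2,3-trans-2-[3,4-bis(benzyloxy)phenyl]-5,7-bis(tert-butyldimethylsilyloxy)chroman-3-ol (both enantiomers) | CC(C)(C)[Si](C)(C)Oc1cc(O[Si](C)(C)C(C)(C)C)c2c(c1)O[C@H](c1ccc(OCc3ccccc3)c(OCc3ccccc3)c1)[C@@H](O)C2.CC(C)(C)[Si](C)(C)Oc1cc(O[Si](C)(C)C(C)(C)C)c2c(c1)O[C@@H](c1ccc(OCc3ccccc3)c(OCc3ccccc3)c1)[C@H](O)C2
F4 | step 2 | 2-(allyloxy)-4,6-bis(tert-butyldimethylsilyloxy)benzaldehyde | O=Cc1c(OCC=C)cc(O[Si](C)(C)C(C)(C)C)cc1O[Si](C)(C)C(C)(C)C
F5 | step 2 | [2-(allyloxy)-4,6-bis(tert-butyldimethylsilyloxy)phenyl]methanol | OCc1c(OCC=C)cc(O[Si](C)(C)C(C)(C)C)cc1O[Si](C)(C)C(C)(C)C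
F6 | step 5 | (2R,3S)-2-[3,4-bis(benzyloxy)phenyl]chromane-3,5,7-triol | Oc1cc(O)c2c(c1)O[C@H](c1ccc(OCc3ccccc3)c(OCc3ccccc3)c1)[C@@H](O)C2
F7 | step 5 | 3,4,5-tris(benzyloxy)benzoyl chloride | O=C(Cl)c1cc(OCc2ccccc2)c(OCc2ccccc2)c(OCc2ccccc2)c1
F8 | step 5 | (2R,3S)-2-[3,4-bis(benzyloxy)phenyl]-3-hydroxychromane-5,7-diyl bis[3,4,5-tris(benzyloxy)benzoate] | O=C(Oc1cc(OC(=O)c2cc(OCc3ccccc3)c(OCc3ccccc3)c(OCc3ccccc3)c2)c2c(c1)O[C@H](c1ccc(OCc3ccccc3)c(OCc3ccccc3)c1)[C@@H](O)C2)c1cc(OCc2ccccc2)c(OCc2ccccc2)c(OCc2ccccc2)c1
F9 | step 3 | 1,2-bis(benzyloxy)-4-ethynylbenzene | C#Cc1ccc(OCc2ccccc2)c(OCc2ccccc2)c1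
A1 | alternative 1 | [2,4,6-tris(tert-butyldimethylsilyloxy)phenyl]acetaldehyde | O=CCc1c(O[Si](C)(C)C(C)(C)C)cc(O[Si](C)(C)C(C)(C)C)cc1O[Si](C)(C)C(C)(C)C
A2 | alternative 1 | (2S,3S)-2-[3,4-bis(benzyloxy)phenyl]-3-[2,4,6-tris(tert-butyldimethylsilyloxy)benzyl]oxirane (trans) | O1[C@@H](c2ccc(OCc3ccccc3)c(OCc3ccccc3)c2)[C@@H]1Cc1c(O[Si](C)(C)C(C)(C)C)cc(O[Si](C)(C)C(C)(C)C)cc1O[Si](C)(C)C(C)(C)C
A3 | alternative 2 | (1R,2S)-2-(benzyloxy)-1-[3,4-bis(benzyloxy)phenyl]-3-[2-bromo-4,6-bis(methoxymethoxy)phenyl]propan-1-ol | O[C@H](c1ccc(OCc2ccccc2)c(OCc2ccccc2)c1)[C@@H](OCc1ccccc1)Cc1c(Br)cc(OCOC)cc1OCOC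
A4 | alternative 2 | 3,3',4'-tri-O-benzyl-5,7-bis-O-(methoxymethyl)-(+)-catechin | COCOc1cc(OCOC)c2c(c1)O[C@H](c1ccc(OCc3ccccc3)c(OCc3ccccc3)c1)[C@@H](OCc1ccccc1)C2
A5 | alternative 3 | (2S)-2-{(R)-[3,5-bis(allyloxy)phenoxy][3,4-bis(benzyloxy)phenyl]methyl}oxirane | C=CCOc1cc(OCC=C)cc(c1)O[C@H](c1ccc(OCc2ccccc2)c(OCc2ccccc2)c1)[C@@H]1CO1
A6 | alternative 3 | 5,7-di-O-allyl-3',4'-di-O-benzyl-(+)-catechin | C=CCOc1cc(OCC=C)c2c(c1)O[C@H](c1ccc(OCc3ccccc3)c(OCc3ccccc3)c1)[C@@H](O)C2
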